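Which flask ends richer in complex with one exchanged: delta, read late with much incoming ligand, or zeta, read early with little?

| setting | noon | spring | delta | zeta |
|---|---|---|---|---|
| starting complex | 0.21 M | 0.21 M | 0.21 M | 0.21 M |
| incoming ligand | 0.14 M | 0.53 M | 0.378 M | 0.120 M |
| remark | run made earlier | run made earlier |  |  |
| time |  |  | 50 min | 15 min |

- noon (time / min: complex with one exchanged / %, starting complex / %): 4.00: 4.1, 96.3; 12.0: 9.1, 89.5; 25.0: 11.7, 84.1; 40.0: 12.4, 80.4; 50.0: 11.5, 79.8
- spring (time / min: complex with one exchanged / %, starting complex / %): 4.00: 13.4, 86.2; 8.00: 22.5, 76.0; 15.0: 28.3, 65.4; 25.0: 30.0, 59.3; 50.0: 23.2, 54.1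

(each reading ± 0.5 percentage points)

- which one finishes higher in amount of complex with one exchanged, in percent of the starting complex charged ("neither" within 2 percentage points) (delta / zeta / neither)
- amount of complex with one exchanged at the end, in percent of the starting complex charged, delta
- amount of complex with one exchanged at the end, in percent of the starting complex charged, zeta

- the analysis behind the earlier runs scatters by 0.5 percentage points, standard deviation
- steps under discussion: complex with two exchanged + incoming ligand <-> leaving ligand + complex with three exchanged; complex with one exchanged + incoming ligand <-> leaving ligand + complex with two exchanged; complex with one exchanged <-> isomer of the product; starting complex + incoming ligand <-> leaving ligand + complex with one exchanged; incoming ligand -> decomposed reagent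

I reckon with what stays, not with what forms: the end amount is the spent fraction of starting complex times the kept share, the part of the spent starting complex still standing as complex with one exchanged (its selectivity). Which number must I know well? At 50.0 min the kept share reads 56.9 % in noon and 50.5 % in spring, at 3.79 times the charged [incoming ligand], and that swing moves the end amount by 2.9 percentage points. The spent fraction goes from 20.2 % to 45.9 %, which moves it by 13 points. So for delta, read at that same time, the spent fraction needs care, and the kept share tolerates a rough value.

Now the numbers. In charged [incoming ligand] delta lies 61.0 % of the way from noon to spring, so I interpolate a kept share for delta of 53.0 %, a spent fraction of 35.9 %, and an end amount of 19.0 %. For zeta I scale noon's spent fraction at 12.0 min in proportion to time and ligand, which gives 11.2 %. Spring's kept share at 15.0 min is 81.8 %; borrowing it, I estimate zeta near 9.16 %.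

The forecast says delta, with 19.8 % for delta and 8.9 % for zeta, figures that differ from mine, on the ground: “This looks first order, so isomerisation, not a second exchange.”

    complex with two exchanged + incoming ligand ⇌ leaving ligand + complex with three exchanged (K = 0.190, k = 5.55 × 10⁻⁵ M⁻¹ s⁻¹)
    complex with one exchanged + incoming ligand ⇌ leaving ligand + complex with two exchanged (K = 1.81, k = 1.51 × 10⁻⁴ M⁻¹ s⁻¹)
    complex with one exchanged ⇌ isomer of the product (K = 2.00, k = 3.15 × 10⁻⁴ s⁻¹)
    starting complex + incoming ligand ⇌ leaving ligand + complex with one exchanged (K = 0.220, k = 0.00126 M⁻¹ s⁻¹)
    incoming ligand → decomposed reagent (k = 2.29 × 10⁻⁴ s⁻¹)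

Delta ends at 20.5 % and zeta at 8.66 %, so delta stands higher, as forecast. Delta's spent fraction, 38.3 %, multiplied by my kept share, 53.0 %, gives 20.3 %. The neighbour of delta charged with 0.23 M spends 28.5 %, which gives 15.1 % against its 16.2 %. Of the two settings that differ, the charge of incoming ligand is the largest single effect : zeta given delta's charge holds 22.5 %, and zeta given delta's time holds 10.7 %. The forecast's choice turns wrong in a longer run: delta read at 500 min holds 4.20 % and zeta read at 150 min holds 6.00 %, a gap of 1.8 points, inside the margin of 2 points.

The numbers in the tables are calculated for substances that don't exist, and the scatter is random.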